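**Retrosynthetic overview**
1. Target ⇒ α-face epoxidation of the C8=C9 alkene of 6α-hydroxydauc-8-en-4β-yl 4-hydroxybenzoate (oxirane formed last).
2. That hydroxy ester ⇒ Evans–Tishchenko reduction of 4β-hydroxydauc-8-en-6-one with a 4-silyloxybenzaldehyde, which sets C6 and places the aroyl group on the tertiary oxygen in one operation.
3. Seven-membered ring ⇒ ring-closing metathesis (C8=C9) of an allyl/methallyl ketone, itself from opening a cyclopentane-fused β-lactone with a methallyl nucleophile (C6–C7).
4. Key disconnection: the β-lactone (five-membered ring; C1, C4, C5) ⇒ chiral carbene homoenolate annulation of (E)-3-methylhexa-2,5-dienal with isopropyl vinyl ketone. The C1–C2 bond joins the β-carbon of an enal to the β-carbon of an enone; C4–C5 aldol and lactonisation follow in the same flask.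
5. Enal ⇒ methylalumination/hydroxymethylation of pent-1-en-4-yne, then oxidation. Ring order: cyclopentane (with β-lactone) → cycloheptene → oxirane.

Assumption (numbering): bicyclic compounds use daucane numbering — C1 ring-fusion carbon with the angular methyl, C2/C3 cyclopentane CH2, C4 carbon bearing isopropyl and oxygen, C5 ring-fusion CH, C6 CH–O, C7 CH2, C8 methyl-bearing carbon, C9, C10 CH2; α is the face opposite the angular methyl.
Assumption (catalyst sense): whichever enantiomer of the triazolium salt delivers the (R) centre at C1 is taken.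

**Step 1**
Reactants: 1 pent-1-en-4-yne
Product: 4 (2E)-3-methylhexa-2,5-dien-1-ol, via alkenyldimethylalane 2 (not isolated), via lithium alkenylaluminate 3 (not isolated)
Conditions: Me3Al (2 equiv), Cp2ZrCl2 (0.2 equiv), CH2Cl2, 0 °C → rt; evaporate excess Me3Al; n-BuLi, hexane/THF, −78 → 0 °C; (CH2O)n, rt; aq. HCl
Reagents that add atoms: trimethylaluminium, C[Al](C)C; paraformaldehyde (reacts as formaldehyde), C=O
Why: Negishi zirconium-catalysed methylalumination adds Me–Al syn across the terminal alkyne only (the isolated alkene is far slower), and the derived aluminate is hydroxymethylated with retention, so the E trisubstituted alkene is fixed here.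

**Step 2**
Reactants: 4 (2E)-3-methylhexa-2,5-dien-1-ol
Product: 5 (2E)-3-methylhexa-2,5-dienal
Conditions: activated MnO2 (15 equiv), CH2Cl2, rt
Reagents that add atoms: none
Why: Neutral allylic oxidation with MnO2 gives the enal without moving the skipped diene or eroding the E geometry; no stereocenter is involved.

**Step 3**
Reactants: 5 (2E)-3-methylhexa-2,5-dienal; 6 4-methylpent-1-en-3-one (isopropyl vinyl ketone)
Product: 7 (1R,2R,5R)-2-methyl-5-(propan-2-yl)-2-(prop-2-en-1-yl)-6-oxabicyclo[3.2.0]heptan-7-one (cis-fused β-lactone; lactone ring and methyl on one face, allyl on the other)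
Conditions: cis-2-mesityl-5a,10b-dihydro-4H,6H-indeno[2,1-b][1,2,4]triazolo[4,3-d][1,4]oxazin-2-ium chloride (10 mol%, enantiomer giving the (1R,2R,5R) lactone), DBU (10 mol%), 6 (3 equiv), ClCH2CH2Cl, 0 °C → rt, slow addition of 5
Reagents that add atoms: none
Why: Proposed new method: the chiral carbene converts 5 into its extended Breslow intermediate, a d3 homoenolate whose β-carbon (C1, normally an acceptor) adds to the acceptor β-carbon (C2) of 6 on the face left open by the indane wall, which fixes the quaternary centre because the enal is geometrically pure; the acyl azolium enolate then closes by aldol onto the isopropyl ketone with the bulky azolium carbonyl next to the small methyl and away from the allyl group, and the tertiary alkoxide acylates itself to give the cis β-lactone and release the catalyst, so O4, C6 and the C1 methyl end on one face; the closest known reaction is the carbene-catalysed enal–enone annulation to cyclopentane-fused β-lactones and cyclopentenes, here extended to a β,β-disubstituted enal and an unsubstituted vinyl ketone.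

**Step 4**
Reactants: 7 the β-lactone; 8 2-methylallylmagnesium chloride (0.5 M in THF)
Product: 11 1-[(1R,2R,5R)-2-hydroxy-5-methyl-2-(propan-2-yl)-5-(prop-2-en-1-yl)cyclopentyl]-3-methylbut-3-en-1-one, via Weinreb amide chloromagnesium alkoxide 9 (not isolated), via tetrahedral magnesium hemiaminal 10 (not isolated)
Conditions: MeNHOMe·HCl (1.5 equiv), iPrMgCl (3.0 equiv), THF, −20 °C; then 8 (3 equiv), −20 → 0 °C; cold aq. NH4Cl
Reagents that add atoms: none
Why: The magnesium amide opens the strained lactone at the acyl carbon to the chelated Weinreb amide, whose tetrahedral adduct with the methallyl Grignard reagent releases the ketone only on quench, so no second addition occurs and C1, C4 and C5 are untouched (Weinreb ketone synthesis).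

**Step 5**
Reactants: 11 the dienyl hydroxy ketone
Product: 12 (1R,4R,5R)-4β-hydroxydauc-8-en-6-one (trans-fused; 5α-H, angular methyl β)
Conditions: second-generation Grubbs catalyst RuCl2(=CHPh)(PCy3)(H2IMes) (5 mol%), 1,4-benzoquinone (10 mol%), CH2Cl2 (5 mM), 40 °C
Reagents that add atoms: none
Why: Ring-closing metathesis of the monosubstituted allyl alkene with the 1,1-disubstituted methallyl alkene closes the trisubstituted cycloheptene, the trans fusion being already fixed by C1 and C5, while benzoquinone suppresses ruthenium hydride migration of the β,γ-double bond.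

**Step 6**
Reactants: 12 (1R,4R,5R)-4β-hydroxydauc-8-en-6-one; 13 4-[(tert-butyldimethylsilyl)oxy]benzaldehyde
Product: 15 (1R,4R,5S,6S)-6α-hydroxydauc-8-en-4β-yl 4-hydroxybenzoate, via silyl-protected hydroxy ester 14 (not isolated)
Conditions: SmI2 (0.3 equiv), 13 (4 equiv), THF, −10 °C; then n-Bu4NF/AcOH (1:1, 6 equiv), 0 °C, same flask
Reagents that add atoms: none
Why: Proposed new method: the hemiacetal formed between the tertiary C4 hydroxyl and 13 on trivalent samarium passes its hydride through a six-membered transition state to the β face of the C6 ketone, giving the 6α-alcohol anti to O4 and leaving the aroyl group on the tertiary oxygen, after which buffered fluoride removes the aryl silyl ether without base-induced acyl migration; the closest known reaction is the SmI2-catalysed Evans–Tishchenko reduction of secondary β-hydroxy ketones, here extended to a tertiary aldol.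

**Step 7**
Reactants: 15 (1R,4R,5S,6S)-6α-hydroxydauc-8-en-4β-yl 4-hydroxybenzoate
Product: 16 (1R,4R,5S,6S,8R,9S)-8α,9α-epoxy-6α-hydroxydaucan-4β-yl 4-hydroxybenzoate (CNP0264773.1)
Conditions: mCPBA (1.1 equiv), CH2Cl2, 0 °C; pH 7 phosphate work-up
Reagents that add atoms: mCPBA, OOC(=O)c1cccc(Cl)c1
Why: Prilezhaev epoxidation of the only electron-rich alkene takes place on the α face, which is opposite the angular C1 methyl and is also the face of the hydrogen-bonding homoallylic 6α-hydroxyl (Henbest effect), setting C8 and C9, while the acyl-deactivated phenol and the ester are inert at 0 °C.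

**Compound list**
1 | pent-1-en-4-yne | C#CCC=C | starting material
2 | dimethyl[(1E)-2-methylpenta-1,4-dien-1-yl]alumane | C=CC/C(C)=C/[Al](C)C | intermediate (not isolated)
3 | lithium butyl(dimethyl)[(1E)-2-methylpenta-1,4-dien-1-yl]aluminate | [Li+].C=CC/C(C)=C/[Al-](C)(C)CCCC | intermediate (not isolated)
4 | (2E)-3-methylhexa-2,5-dien-1-ol | C=CC/C(C)=C/CO | intermediate
5 | (2E)-3-methylhexa-2,5-dienal | C=CC/C(C)=C/C=O | intermediate
6 | 4-methylpent-1-en-3-one (isopropyl vinyl ketone) | C=CC(=O)C(C)C | starting material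
7 | (1R,2R,5R)-2-methyl-5-(propan-2-yl)-2-(prop-2-en-1-yl)-6-oxabicyclo[3.2.0]heptan-7-one | CC(C)[C@]12CC[C@](C)(CC=C)[C@H]1C(=O)O2 | intermediate
8 | 2-methylallylmagnesium chloride | CC(=C)C[Mg]Cl | starting material
9 | chloromagnesium alkoxide of (1R,2R,5R)-2-hydroxy-N-methoxy-N,5-dimethyl-2-(propan-2-yl)-5-(prop-2-en-1-yl)cyclopentane-1-carboxamide | CC(C)[C@]1(O[Mg]Cl)CC[C@](C)(CC=C)[C@H]1C(=O)N(C)OC | intermediate (not isolated)
10 | bis(chloromagnesium) tetrahedral adduct of 9 with the methallyl group (hemiaminal carbon unassigned) | CC(C)[C@]1(O[Mg]Cl)CC[C@](C)(CC=C)[C@H]1C(O[Mg]Cl)(CC(C)=C)N(C)OC | intermediate (not isolated)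
11 | 1-[(1R,2R,5R)-2-hydroxy-5-methyl-2-(propan-2-yl)-5-(prop-2-en-1-yl)cyclopentyl]-3-methylbut-3-en-1-one | CC(C)[C@]1(O)CC[C@](C)(CC=C)[C@H]1C(=O)CC(C)=C | intermediate
12 | (1R,4R,5R)-4β-hydroxydauc-8-en-6-one | CC(C)[C@]1(O)CC[C@]2(C)CC=C(C)CC(=O)[C@H]21 | intermediate
13 | 4-[(tert-butyldimethylsilyl)oxy]benzaldehyde | O=Cc1ccc(O[Si](C)(C)C(C)(C)C)cc1 | starting material
14 | (1R,4R,5S,6S)-6α-hydroxydauc-8-en-4β-yl 4-[(tert-butyldimethylsilyl)oxy]benzoate | CC(C)[C@]1(OC(=O)c2ccc(O[Si](C)(C)C(C)(C)C)cc2)CC[C@]2(C)CC=C(C)C[C@H](O)[C@H]21 | intermediate (not isolated)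
15 | (1R,4R,5S,6S)-6α-hydroxydauc-8-en-4β-yl 4-hydroxybenzoate | CC(C)[C@]1(OC(=O)c2ccc(O)cc2)CC[C@]2(C)CC=C(C)C[C@H](O)[C@H]21 | intermediate
16 | (1R,4R,5S,6S,8R,9S)-8α,9α-epoxy-6α-hydroxydaucan-4β-yl 4-hydroxybenzoate | CC(C)[C@]1(OC(=O)c2ccc(O)cc2)CC[C@]2(C)C[C@@H]3O[C@]3(C)C[C@H](O)[C@H]21 | target

**Totals and risks**
Total step count: 7. Longest linear sequence: 7 steps (1 → 16); 6, 8 and 13 enter as purchased.

The three steps most likely to fail are steps 3, 6 and 4.

Step 3 (carbene annulation). The risks are base-induced conjugation of the skipped dienal, β-protonation or Stetter diversion of the hindered homoenolate, and modest methyl/allyl discrimination in the ring closure. The fallback separates the conjugate addition from the ring closure. It sets out from 5 and 6: the same triazolium/DBU system in THF–MeOH stops after the homoenolate addition and methanolysis of the acyl azolium, giving the keto ester methyl (3R)-3,7-dimethyl-6-oxo-3-(prop-2-en-1-yl)octanoate F1. LiOH in THF–H2O gives the keto acid (3R)-3,7-dimethyl-6-oxo-3-(prop-2-en-1-yl)octanoic acid F2. A nucleophile-catalysed aldol lactonisation of F2 (2-bromo-1-propylpyridinium triflate, iPr2NEt, 4-pyrrolidinopyridine or a chiral isothiourea, CH2Cl2, rt) then forms the cyclopentane and the β-lactone, and the sequence comes back to the route at 7.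

Step 6 (Evans–Tishchenko on a tertiary aldol). The risks are that the hindered hemiacetal does not form, that retro-aldol opens the cyclopentane, or that the aroyl group migrates to O6. The fallback sets out from 12 and reduces first, then acylates. Me4NBH(OAc)3 in MeCN/AcOH at −20 °C delivers hydride from the O4-bound boron to give dauc-8-ene-4β,6α-diol (jaeschkeanadiol) F3. Et3SiCl and imidazole silylate only the secondary hydroxyl, giving 6α-(triethylsilyloxy)dauc-8-en-4β-ol F4. Separately, 13 is oxidised (NaClO2, NaH2PO4, 2-methylbut-2-ene) to 4-[(tert-butyldimethylsilyl)oxy]benzoic acid F5 and converted with oxalyl chloride into 4-[(tert-butyldimethylsilyl)oxy]benzoyl chloride F6. The lithium alkoxide of F4 (n-BuLi, THF, −78 °C) is acylated with F6 to 6α-(triethylsilyloxy)dauc-8-en-4β-yl 4-[(tert-butyldimethylsilyl)oxy]benzoate F7. HF·pyridine in THF/pyridine removes both silyl groups, and the sequence comes back to the route at 15.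

Step 4 (one-flask amide opening and Grignard addition). The risks are a sluggish addition at the carbonyl flanked by two quaternary carbons, and conjugation of the β,γ-enone on quench. The fallback sets out from 7 and goes through the aldehyde oxidation level. LiAlH4 in THF at 0 °C gives (1R,2S,3R)-2-(hydroxymethyl)-3-methyl-1-(propan-2-yl)-3-(prop-2-en-1-yl)cyclopentan-1-ol F8. TEMPO/PhI(OAc)2 oxidises only the primary alcohol, giving (1R,2R,5R)-2-hydroxy-5-methyl-2-(propan-2-yl)-5-(prop-2-en-1-yl)cyclopentane-1-carbaldehyde F9. Reagent 8 adds at −78 °C to give (1R,2S,3R)-2-(1-hydroxy-3-methylbut-3-en-1-yl)-3-methyl-1-(propan-2-yl)-3-(prop-2-en-1-yl)cyclopentan-1-ol F10 as carbinol epimers. Dess–Martin periodinane oxidises the secondary alcohol, and the sequence comes back to the route at 11.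

**Further compounds**
F1 | step 3 | methyl (3R)-3,7-dimethyl-6-oxo-3-(prop-2-en-1-yl)octanoate | CC(C)C(=O)CC[C@](C)(CC=C)CC(=O)OC
F2 | step 3 | (3R)-3,7-dimethyl-6-oxo-3-(prop-2-en-1-yl)octanoic acid | CC(C)C(=O)CC[C@](C)(CC=C)CC(=O)O
F3 | step 6 | (1R,4R,5S,6S)-dauc-8-ene-4β,6α-diol (jaeschkeanadiol) | CC(C)[C@]1(O)CC[C@]2(C)CC=C(C)C[C@H](O)[C@H]21
F4 | step 6 | 6α-(triethylsilyloxy)dauc-8-en-4β-ol | CC(C)[C@]1(O)CC[C@]2(C)CC=C(C)C[C@H](O[Si](CC)(CC)CC)[C@H]21
F5 | step 6 | 4-[(tert-butyldimethylsilyl)oxy]benzoic acid | OC(=O)c1ccc(O[Si](C)(C)C(C)(C)C)cc1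
F6 | step 6 | 4-[(tert-butyldimethylsilyl)oxy]benzoyl chloride | ClC(=O)c1ccc(O[Si](C)(C)C(C)(C)C)cc1
F7 | step 6 | 6α-(triethylsilyloxy)dauc-8-en-4β-yl 4-[(tert-butyldimethylsilyl)oxy]benzoate | CC(C)[C@]1(OC(=O)c2ccc(O[Si](C)(C)C(C)(C)C)cc2)CC[C@]2(C)CC=C(C)C[C@H](O[Si](CC)(CC)CC)[C@H]21
F8 | step 4 | (1R,2S,3R)-2-(hydroxymethyl)-3-methyl-1-(propan-2-yl)-3-(prop-2-en-1-yl)cyclopentan-1-ol | CC(C)[C@]1(O)CC[C@](C)(CC=C)[C@H]1CO
F9 | step 4 | (1R,2R,5R)-2-hydroxy-5-methyl-2-(propan-2-yl)-5-(prop-2-en-1-yl)cyclopentane-1-carbaldehyde | CC(C)[C@]1(O)CC[C@](C)(CC=C)[C@H]1C=O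
F10 | step 4 | (1R,2S,3R)-2-(1-hydroxy-3-methylbut-3-en-1-yl)-3-methyl-1-(propan-2-yl)-3-(prop-2-en-1-yl)cyclopentan-1-ol (carbinol epimers) | CC(C)[C@]1(O)CC[C@](C)(CC=C)[C@H]1C(O)CC(C)=C
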